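# Proposed total synthesis of target 19

## The problem

The target 19 is a depside in which the carbonyl of 4-O-methylhaematommic acid (ring A, C1–C6, C1 bearing the ester carbonyl) is bound to O-1' of a hexasubstituted ring B (C1' O-acyl, C2' CH3, C3' CO2H, C4' OH, C5' CHO, C6' OH), and this single ester bond is the only link between the rings. The ester is crowded from both sides, the acyl carbon lying between C2–OH and C6–CH3 and the phenolic oxygen between C2'–CH3 and C6'–OH, so direct esterification is slow and would have to pick O-1' out of three ring B oxygens. The molecule has no stereocentre, so nothing has to be relayed or controlled; the questions are regiochemical (which oxygen is acylated, where the two formyl groups enter) and chemoselective. The fragile parts are the two aldehydes, the free β-resorcylic acid at C3' (decarboxylation on heating or in acid) and the aryl ester, which base can cleave or shift to the neighbouring C6'–OH, so the closing steps must be mild and non-basic. Ring B carries six substituents of five kinds, which rules out building it by successive aromatic substitutions. The opening lies in the 1,3-relationship of the C4' and C6' oxygens with the C3' carboxyl beside them: ring B is the enol of a 4-carboxycyclohexane-1,3-dione in which C1' is an sp3 carbinol carbon alpha to a ketone. Its C1'–O bond can therefore come from SN2 alkylation of the ring A carboxylate, and C5' remains the one unsubstituted position for a late formylation.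

## Retrosynthesis

**19 from 18.** The last bonds cut are protecting-group C–O bonds: the tert-butyl ester at C3', the MOM ether on O-2 and the dioxolane on the C3 aldehyde of 18 all fall in one aqueous acid treatment. This is preferred over ending with a formylation, because the decarboxylation-prone acid is then freed in a cold, non-basic final step. The forward reaction only has to be clean acidolysis.

**18 from 16.** The C5'–CHO bond is cut next. C5' is the only free carbon of ring B and is ortho to both phenols. Ring A in 16 has no free phenol, so a magnesium phenoxide-directed formylation, passing through hydroxymethyl compound 17, can only act on ring B, and its basic medium tolerates the three acid-labile groups. Formylating after deprotection would expose the free acid to acidic electrophilic conditions instead.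

**16 from 15.** No skeletal bond is cut; the oxidation level is lowered by two hydrogens. The resorcinol 16 becomes the cyclohexane-1,3-dione 15, whose C1', C2' and C3' are sp3. This is what turns the phenolic oxygen O-1' into an alkoxy oxygen. The forward reaction is a dehydrogenation driven by aromatisation.

**15 from 12 and 13.** The ring is opened at C2'–C3' and C4'–C5'. This splits 15 into di-tert-butyl malonate 13, which supplies C3', C4' and the carboxyl, and the enone 12, which supplies C5', C6', C1', C2' and the methyl group with the ester already in place. The open-chain Michael adduct 14 lies between them. The other dimedone-type cut (C2'–C3' and C5'–C6', acetoacetate plus a crotonate) is held in reserve. The forward step must add a stabilised carbanion to an alpha-aroyloxy enone and close a Claisen ring without disturbing the aroyl ester.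

**12 from 9 via 10.** The C2'=C1' double bond of 12 is traced to the β-hydroxy ketone 10, dehydrated through its mesylate 11, and 10 in turn to the symmetrical 1,3-diketone 9. The symmetry of 9 means the monoreduction has no regiochemical question, only one of stopping after one hydride.

**9 from 7 and 8.** The C1'–O bond is cut as an SN2 alkylation of the carboxylate of 7 by 3-chloropentane-2,4-dione 8. This replaces the hindered acylation of a ring B phenol by attack of an unhindered carboxylate oxygen on an activated secondary chloride, and it fixes which ring B oxygen carries the acyl group before ring B exists.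

**7 from 1.** The acid 7 is reached from methyl orsellinate 1 in five steps: the methyl ester 6 is saponified, the phenol of 5 is protected as its MOM ether, the aldehyde of 4 is masked as a dioxolane, the C3–CHO bond is made by phenoxide-directed formylation of methyl everninate 2 through hydroxymethyl compound 3, and the C4–OMe bond by selective methylation of 1. Methylation before formylation is chosen so that the only phenol left to direct the formylation has a single free ortho carbon, C3.

## Roads not taken

**Alternative 1: ring A from a 2-pyrone.** Ring A would be cut at C3–C4 and C5–C6. Forward, the ring B aryl pyrone ester A1 takes up 1,1-dimethoxyethene A2 across pyrone C3 and C6; the bicyclic adduct then extrudes its lactone bridge and eliminates one alkoxy group, giving the depside A3.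
- Merits: the 4-methoxy and 2-benzyloxy groups of ring A are differentiated at birth, the cycloaddition is thermal and neutral, and no oxidation step is needed. As a ring-forming event it is probably more dependable than an anionic annulation on an alpha-aroyloxy enone.
- Weak points: A3 has neither formyl group, so two formylations must follow on the assembled depside, one of them at C3 of ring A against the competing C5. The acyl carbon of A1 is still flanked by two ortho substituents and must still be joined to the flanked ring B phenol, so the hindered esterification is moved, not removed. The pentasubstituted ring B phenol needs a synthesis of its own.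
- Comparison: the chosen plan sets against the more reliable cycloaddition an ester bond made by SN2, a ring B assembled from three simple pieces, and a ring A aldehyde installed early where ortho control is enforced.

**Alternative 2: biomimetic aldol folding.** Ring A would be cut between C1 and C6. Forward, the aryl 3,5,7-trioxooctanoate A4 cyclises by aldol attack of C2 on the C7 ketone, then dehydrates and enolises to the aryl orsellinate A5.
- Merits: the ester bond of A4 can be made from an unhindered acyl donor (an acylketene trapped by the phenol), which in this one respect is at least as good as the alkylation used here. Ring A forms under mild conditions.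
- Weak points: in A4 the ester is an unhindered aryl (active) ester, so O-cyclisation to a 4-hydroxy-2-pyrone or Claisen C-acylation, both expelling the ring B phenoxide, compete with the aldol. A5 still needs selective 4-O-methylation, C3 formylation, MOM removal and C5' formylation on the sensitive depside. The ring B phenol again needs separate preparation.
- Comparison: the chosen plan spends more steps before its key step. In return, the ester carbonyl exposed to base is the di-ortho-substituted aroyl group, which resists addition, and only one formylation remains after the rings are joined.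

**Alternative 3: siloxydiene–ynoate benzannulation.** Ring B would be cut at C1'–C2' and C3'–C4'. Forward, the bis(silyl) dienol ether A6 adds to tert-butyl but-2-ynoate A7; elimination of the silylated ester alkoxy group and enolisation give A8, which is identical with compound 16 of the chosen route.
- Merits: A8 is reached at the aromatic oxidation level, with no reduction, dehydration or dehydrogenation. From acid 7 this would save about two steps. In step count and redox economy this road is better.
- Weak points: but-2-ynoates such as A7 are sluggish partners. The new C1'–C2' bond must join the diene terminus carrying the bulky aroyloxy group to the methyl-bearing alkyne carbon. Forcing with heat or a Lewis acid endangers the acetal, the MOM group and the moisture-sensitive diene A6, and Michael addition followed by O-lactonisation to a pyrone is a known diversion.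
- Comparison: the chosen plan offers anionic steps of classical type with cheap reagents, and a stabilised carbanion adding to an enone is more forgiving than this cycloaddition. Since A8 equals 16, the benzannulation remains a possible second entry to the same endgame.

Key step: step 9

Remark: 19 is achiral. Compounds 10, 11, 14 and 15 are racemic diastereomer mixtures whose sp3 centres vanish in steps 8 and 10, and 12 is drawn as the Z isomer although either geometry would serve. In the step lines "aroate", "aroyl" and "aroyloxy" stand for the 3-(1,3-dioxolan-2-yl)-4-methoxy-2-(methoxymethoxy)-6-methylbenzoate, -benzoyl and -benzoyloxy groups. Ring B atoms are numbered C1'–C6' as in the first section.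

## Route

Step 1
Reactants: 1 methyl orsellinate (methyl 2,4-dihydroxy-6-methylbenzoate)
Product: 2 methyl everninate (methyl 2-hydroxy-4-methoxy-6-methylbenzoate)
Conditions: MeI (1.05 equiv), K2CO3, acetone, reflux
Reagents that add atoms: iodomethane, CI
Why: Williamson O-methylation; the C2 hydroxyl is hydrogen-bonded to the ester carbonyl and far less reactive, so one equivalent of MeI should go to the C4 hydroxyl.

Step 2
Reactants: 2 methyl everninate
Product: 4 methyl 3-formyl-2-hydroxy-4-methoxy-6-methylbenzoate, via hydroxymethyl phenol 3 (not isolated)
Conditions: MgCl2, Et3N, (CH2O)n, MeCN, reflux; aq. HCl work-up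
Reagents that add atoms: formaldehyde (from paraformaldehyde), C=O
Why: Magnesium-mediated ortho-formylation (Casnati–Skattebøl type): the magnesium phenoxide delivers formaldehyde to its only free ortho carbon, C3, and a second formaldehyde oxidises 3 by Oppenauer-type hydride transfer. C5, para to the hydroxyl, cannot be reached by this mechanism.

Step 3
Reactants: 4 methyl 3-formyl-2-hydroxy-4-methoxy-6-methylbenzoate
Product: 5 methyl 3-(1,3-dioxolan-2-yl)-2-hydroxy-4-methoxy-6-methylbenzoate
Conditions: HOCH2CH2OH, TsOH·H2O (cat.), benzene, reflux, Dean–Stark; Et3N quench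
Reagents that add atoms: ethane-1,2-diol, OCCO
Why: Acid-catalysed acetalisation driven by azeotropic removal of water. It is placed before O-protection because a MOM ether would not survive the acid, whereas the hindered methyl ester does.

Step 4
Reactants: 5 methyl 3-(1,3-dioxolan-2-yl)-2-hydroxy-4-methoxy-6-methylbenzoate
Product: 6 methyl 3-(1,3-dioxolan-2-yl)-4-methoxy-2-(methoxymethoxy)-6-methylbenzoate
Conditions: NaH, MOMCl, DMF, 0 °C to rt
Reagents that add atoms: chloromethyl methyl ether, COCCl
Why: O-alkylation of the sodium phenoxide (Williamson type); the basic medium leaves the dioxolane and the ester untouched.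

Step 5
Reactants: 6 methyl 3-(1,3-dioxolan-2-yl)-4-methoxy-2-(methoxymethoxy)-6-methylbenzoate
Product: 7 3-(1,3-dioxolan-2-yl)-4-methoxy-2-(methoxymethoxy)-6-methylbenzoic acid
Conditions: KOH, DMSO/H2O, 90 °C; then cold 1 M HCl to pH 3–4, EtOAc, 0 °C
Reagents that add atoms: potassium hydroxide, [K+].[OH-]
Why: Saponification of a di-ortho-substituted methyl benzoate, which needs poorly solvated hydroxide in hot DMSO. Both acetal-type groups are stable to base, and a brief cold acidification should free the acid without hydrolysing them.

Step 6
Reactants: 7 3-(1,3-dioxolan-2-yl)-4-methoxy-2-(methoxymethoxy)-6-methylbenzoic acid; 8 3-chloropentane-2,4-dione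
Product: 9 2,4-dioxopentan-3-yl aroate
Conditions: Cs2CO3 (0.55 equiv), DMF, rt; then 8, 0 °C to rt
Reagents that add atoms: none
Why: SN2 displacement of chloride from a carbon activated by two carbonyl groups by the cesium carboxylate. The C1'–O bond forms at the unhindered carboxylate oxygen, so no tetrahedral intermediate at the crowded acyl carbon is needed, and the absence of excess base keeps 8 from being lost as its enolate.

Step 7
Reactants: 9 2,4-dioxopentan-3-yl aroate
Product: 10 4-hydroxy-2-oxopentan-3-yl aroate (diastereomer mixture)
Conditions: NaBH4 (0.3 equiv), EtOH/THF, −78 to −40 °C; acetone, then aq. NH4Cl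
Reagents that add atoms: none
Why: Hydride reduction of one of two equivalent ketone carbonyls with a substoichiometric charge of NaBH4 at low temperature. The two new sp3 centres are not controlled because both are destroyed in step 8, and unreacted 9 can be recycled.

Step 8
Reactants: 10 4-hydroxy-2-oxopentan-3-yl aroate
Product: 12 (Z)-4-oxopent-2-en-3-yl aroate, via mesylate 11 (not isolated)
Conditions: MsCl, Et3N (3 equiv), CH2Cl2, 0 °C to rt
Reagents that add atoms: none
Why: Mesylation followed by E1cB elimination through the acidic C–H that carries the aroyloxy group and is alpha to the ketone. The conjugated enone should form mainly as the Z isomer (methyl trans to acetyl), and its geometry is of no consequence for step 9.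

Step 9
Reactants: 12 (Z)-4-oxopent-2-en-3-yl aroate; 13 di-tert-butyl malonate
Product: 15 tert-butyl 5-(aroyloxy)-6-methyl-2,4-dioxocyclohexane-1-carboxylate (diastereomer mixture), via Michael adduct 14 (not isolated)
Conditions: KOtBu (1.2 equiv), THF/tBuOH, 0 to 45 °C; then AcOH (1.2 equiv), 0 °C
Reagents that add atoms: none
Why: KOtBu deprotonates 13 and the malonate anion adds to the methyl-bearing β-carbon of 12 (C2'–C3' bond), giving 14 as its alpha-aroyloxy ketone enolate. Proton exchange through tBuOH makes the methyl ketone enolate available, and it attacks one tert-butyl ester in a 6-(enolendo)-exo-trig Claisen (Dieckmann-type) closure (C4'–C5' bond) that expels tert-butoxide. Deprotonation of the resulting 1,3-dione at C5' is essentially irreversible and pulls the reversible Michael step forward. The closest known reaction is the dimedone-type Michael–Claisen annulation of malonates with enones, as used for dihydroorsellinates. The three sp3 centres C1', C2' and C3' form without control and all are erased in step 10. There is no regiochemical choice, since the malonate is the only Michael donor and the methyl ketone the only enolate that can close a six-membered ring. The selectivity needed is chemoselectivity: the aroyl ester must survive tert-butoxide, a 5-exo attack by the C5' enolate and an O-to-O acyl shift within the enediolate. It is secured by the two ortho substituents (OMOM at C2, CH3 at C6), which block the tetrahedral intermediate at the aroyl carbonyl, and by the non-nucleophilic tert-butoxide, while the tert-butyl esters exclude transesterification and leave a carboxyl protecting group that acid removes at the end.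

Step 10
Reactants: 15 tert-butyl 5-(aroyloxy)-6-methyl-2,4-dioxocyclohexane-1-carboxylate
Product: 16 tert-butyl 3-(aroyloxy)-4,6-dihydroxy-2-methylbenzoate
Conditions: DDQ (1.1 equiv), dry 1,4-dioxane, rt to 60 °C
Reagents that add atoms: none
Why: Quinone dehydrogenation of a 4-alkoxycarbonylcyclohexane-1,3-dione to a β-resorcylate: hydride abstraction from the dienol tautomer and proton loss remove two ring hydrogens, with aromatisation as the driving force. The neutral anhydrous medium should spare the dioxolane, the MOM ether and the tert-butyl ester.

Step 11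
Reactants: 16 tert-butyl 3-(aroyloxy)-4,6-dihydroxy-2-methylbenzoate
Product: 18 tert-butyl 3-(aroyloxy)-5-formyl-4,6-dihydroxy-2-methylbenzoate, via hydroxymethyl resorcinol 17 (not isolated)
Conditions: MgCl2, Et3N, (CH2O)n, THF, 65 °C; aq. NH4Cl work-up
Reagents that add atoms: formaldehyde (from paraformaldehyde), C=O
Why: Magnesium-mediated ortho-formylation as in step 2: only ring B has free phenols, and C5' is its one unsubstituted carbon, ortho to both, so ring A cannot compete. The basic conditions are compatible with all three acid-labile groups.

Step 12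
Reactants: 18 tert-butyl 3-(aroyloxy)-5-formyl-4,6-dihydroxy-2-methylbenzoate
Product: 19 target
Conditions: TFA/CH2Cl2/H2O (10:10:1), 0 °C to rt
Reagents that add atoms: water, O
Why: One acidolysis removes all three groups: the tert-butyl ester by alkyl–oxygen cleavage, the MOM ether and the dioxolane by hydrolysis. It is a cold, non-basic last step, so the aryl ester is not exposed to base and the decarboxylation-prone acid is freed only at the end.

## Compound list

1 | methyl orsellinate (methyl 2,4-dihydroxy-6-methylbenzoate) | COC(=O)c1c(C)cc(O)cc1O | starting material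
2 | methyl everninate (methyl 2-hydroxy-4-methoxy-6-methylbenzoate) | COC(=O)c1c(C)cc(OC)cc1O | intermediate
3 | methyl 2-hydroxy-3-(hydroxymethyl)-4-methoxy-6-methylbenzoate | COC(=O)c1c(C)cc(OC)c(CO)c1O | intermediate (not isolated)
4 | methyl 3-formyl-2-hydroxy-4-methoxy-6-methylbenzoate | COC(=O)c1c(C)cc(OC)c(C=O)c1O | intermediate
5 | methyl 3-(1,3-dioxolan-2-yl)-2-hydroxy-4-methoxy-6-methylbenzoate | COC(=O)c1c(C)cc(OC)c(C2OCCO2)c1O | intermediate
6 | methyl 3-(1,3-dioxolan-2-yl)-4-methoxy-2-(methoxymethoxy)-6-methylbenzoate | COC(=O)c1c(C)cc(OC)c(C2OCCO2)c1OCOC | intermediate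
7 | 3-(1,3-dioxolan-2-yl)-4-methoxy-2-(methoxymethoxy)-6-methylbenzoic acid | OC(=O)c1c(C)cc(OC)c(C2OCCO2)c1OCOC | intermediate
8 | 3-chloropentane-2,4-dione | CC(=O)C(Cl)C(C)=O | starting material
9 | 2,4-dioxopentan-3-yl 3-(1,3-dioxolan-2-yl)-4-methoxy-2-(methoxymethoxy)-6-methylbenzoate | CC(=O)C(OC(=O)c1c(C)cc(OC)c(C2OCCO2)c1OCOC)C(C)=O | intermediate
10 | 4-hydroxy-2-oxopentan-3-yl 3-(1,3-dioxolan-2-yl)-4-methoxy-2-(methoxymethoxy)-6-methylbenzoate (racemic diastereomer mixture) | CC(O)C(OC(=O)c1c(C)cc(OC)c(C2OCCO2)c1OCOC)C(C)=O | intermediate
11 | 4-(methanesulfonyloxy)-2-oxopentan-3-yl 3-(1,3-dioxolan-2-yl)-4-methoxy-2-(methoxymethoxy)-6-methylbenzoate (racemic diastereomer mixture) | CC(OS(C)(=O)=O)C(OC(=O)c1c(C)cc(OC)c(C2OCCO2)c1OCOC)C(C)=O | intermediate (not isolated)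
12 | (Z)-4-oxopent-2-en-3-yl 3-(1,3-dioxolan-2-yl)-4-methoxy-2-(methoxymethoxy)-6-methylbenzoate | C/C=C(\OC(=O)c1c(C)cc(OC)c(C2OCCO2)c1OCOC)C(C)=O | intermediate
13 | di-tert-butyl malonate | CC(C)(C)OC(=O)CC(=O)OC(C)(C)C | starting material
14 | di-tert-butyl 2-(3-{[3-(1,3-dioxolan-2-yl)-4-methoxy-2-(methoxymethoxy)-6-methylbenzoyl]oxy}-4-oxopentan-2-yl)propanedioate (racemic diastereomer mixture) | CC(=O)C(OC(=O)c1c(C)cc(OC)c(C2OCCO2)c1OCOC)C(C)C(C(=O)OC(C)(C)C)C(=O)OC(C)(C)C | intermediate (not isolated)
15 | tert-butyl 5-{[3-(1,3-dioxolan-2-yl)-4-methoxy-2-(methoxymethoxy)-6-methylbenzoyl]oxy}-6-methyl-2,4-dioxocyclohexane-1-carboxylate (racemic diastereomer mixture, drawn as the triketo tautomer) | CC1C(C(=O)OC(C)(C)C)C(=O)CC(=O)C1OC(=O)c2c(C)cc(OC)c(C3OCCO3)c2OCOC | intermediate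
16 | tert-butyl 3-{[3-(1,3-dioxolan-2-yl)-4-methoxy-2-(methoxymethoxy)-6-methylbenzoyl]oxy}-4,6-dihydroxy-2-methylbenzoate | Cc1c(C(=O)OC(C)(C)C)c(O)cc(O)c1OC(=O)c2c(C)cc(OC)c(C3OCCO3)c2OCOC | intermediate
17 | tert-butyl 3-{[3-(1,3-dioxolan-2-yl)-4-methoxy-2-(methoxymethoxy)-6-methylbenzoyl]oxy}-4,6-dihydroxy-5-(hydroxymethyl)-2-methylbenzoate | Cc1c(C(=O)OC(C)(C)C)c(O)c(CO)c(O)c1OC(=O)c2c(C)cc(OC)c(C3OCCO3)c2OCOC | intermediate (not isolated)
18 | tert-butyl 3-{[3-(1,3-dioxolan-2-yl)-4-methoxy-2-(methoxymethoxy)-6-methylbenzoyl]oxy}-5-formyl-4,6-dihydroxy-2-methylbenzoate | Cc1c(C(=O)OC(C)(C)C)c(O)c(C=O)c(O)c1OC(=O)c2c(C)cc(OC)c(C3OCCO3)c2OCOC | intermediate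
19 | 3-formyl-5-[(3-formyl-2-hydroxy-4-methoxy-6-methylbenzoyl)oxy]-2,4-dihydroxy-6-methylbenzoic acid | COc1cc(C)c(C(=O)Oc2c(C)c(C(=O)O)c(O)c(C=O)c2O)c(O)c1C=O | target

## Step count and least certain steps

Total: 12 steps. Longest linear sequence: 12 steps, from methyl orsellinate 1 to 19; compounds 8 and 13 enter as purchased reagents.

**Step 9 (key step).** The most likely failure is acyl transfer out of the aroyl ester while the open-chain adduct waits to cyclise. This could happen by an O-to-O shift in the enediolate or by a five-membered closure of the methyl ketone enolate onto the aroyl carbonyl. Closure onto a bulky tert-butyl ester is slow, which also gives time for retro-Michael loss.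

The fallback keeps ring B as a cyclohexane-1,3-dione but reverses the roles of the two three-carbon pieces; it sets out from acid 7 and comes back at 15. The cesium salt of 7 is alkylated with methyl 2-chloroacetoacetate to give methyl 2-{[3-(1,3-dioxolan-2-yl)-4-methoxy-2-(methoxymethoxy)-6-methylbenzoyl]oxy}-3-oxobutanoate F1. NaBH4 reduces only its ketone, since the ester is inert, to methyl 2-(aroyloxy)-3-hydroxybutanoate F2. MsCl/Et3N converts F2, through the mesylate methyl 2-(aroyloxy)-3-(methanesulfonyloxy)butanoate F3, into methyl (Z)-2-(aroyloxy)but-2-enoate F4. tert-Butyl acetoacetate and KOtBu then add through the acetoacetate C2 to the β-carbon of F4, giving the adduct 1-tert-butyl 5-methyl 2-acetyl-4-(aroyloxy)-3-methylpentanedioate F5, whose acetyl methyl group closes onto the methyl ester (C5'–C6' bond in place of C4'–C5'), the classical crotonate–acetoacetate route to dihydroorsellinates, to give 15. In this variant C1' is alpha to an ester, not a ketone, until the ring has closed, and the ester attacked is a methyl ester.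

**Step 7.** The monoreduction may run on to the diol, because the hydroxy ketone 10 is about as reducible as 9. It may also stall if 9 is held as its enolate, and the new hydroxyl invites acyl migration from the neighbouring oxygen.

The fallback avoids hydride altogether. It sets out from 9 and comes back at 12, bypassing 10 and 11. O-triflation of the enol of 9 (Tf2O, iPr2NEt, CH2Cl2, −78 °C) gives the enol triflate 3-(aroyloxy)-4-oxopent-2-en-2-yl trifluoromethanesulfonate F6. Palladium-catalysed formate reduction (Pd(OAc)2, PPh3, HCO2H, Bu3N, DMF, 60 °C; zerovalent palladium inserts into the C–OTf bond and formate delivers hydride) then gives 12.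

**Step 10.** DDQ may add to the highly enolic C5' instead of abstracting hydride, or may abstract the benzylic acetal hydrogen of the alkoxy-rich ring A, and forcing conditions would favour the latter.

The fallback is a polar selenoxide sequence that sets out from 15 and comes back at 16. The dianion of 15 (lithium diisopropylamide, 2.2 equiv, THF, −78 °C) is selenenylated with PhSeBr at C3', the last-formed carbanion, to give tert-butyl 5-(aroyloxy)-6-methyl-2,4-dioxo-1-(phenylselanyl)cyclohexane-1-carboxylate F7. Oxidation with H2O2/pyridine at 0 °C gives the selenoxide, tert-butyl 5-(aroyloxy)-6-methyl-2,4-dioxo-1-(phenylseleninyl)cyclohexane-1-carboxylate F8. Syn-elimination towards C2'–H and enolisation then give 16.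

**Step 11.** The basic, warm medium may let the aroyl group wander to the adjacent C6' phenoxide or be cleaved. The hydroxymethyl stage 17 may also be intercepted by a second electron-rich ring B to give a diarylmethane before it is oxidised.

The fallback reverses the order of the endgame and uses an acidic electrophilic formylation. It sets out from 16 and comes back at 19. Aqueous TFA removes the three protecting groups to give 3-[(3-formyl-2-hydroxy-4-methoxy-6-methylbenzoyl)oxy]-4,6-dihydroxy-2-methylbenzoic acid F9. Rieche formylation (Cl2CHOMe, TiCl4, CH2Cl2, −10 to 0 °C) at C5', the only free position of the activated ring, gives the chloro ether 3-[chloro(methoxy)methyl]-5-[(3-formyl-2-hydroxy-4-methoxy-6-methylbenzoyl)oxy]-2,4-dihydroxy-6-methylbenzoic acid F10, which cold aqueous HCl hydrolyses to 19. Ring A is deactivated by its aldehyde and ester and should not compete.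

## Further compounds

F1 | step 9 | methyl 2-{[3-(1,3-dioxolan-2-yl)-4-methoxy-2-(methoxymethoxy)-6-methylbenzoyl]oxy}-3-oxobutanoate | CC(=O)C(OC(=O)c1c(C)cc(OC)c(C2OCCO2)c1OCOC)C(=O)OC
F2 | step 9 | methyl 2-{[3-(1,3-dioxolan-2-yl)-4-methoxy-2-(methoxymethoxy)-6-methylbenzoyl]oxy}-3-hydroxybutanoate (diastereomer mixture) | CC(O)C(OC(=O)c1c(C)cc(OC)c(C2OCCO2)c1OCOC)C(=O)OC
F3 | step 9 | methyl 2-{[3-(1,3-dioxolan-2-yl)-4-methoxy-2-(methoxymethoxy)-6-methylbenzoyl]oxy}-3-(methanesulfonyloxy)butanoate (diastereomer mixture) | CC(OS(C)(=O)=O)C(OC(=O)c1c(C)cc(OC)c(C2OCCO2)c1OCOC)C(=O)OC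
F4 | step 9 | methyl (Z)-2-{[3-(1,3-dioxolan-2-yl)-4-methoxy-2-(methoxymethoxy)-6-methylbenzoyl]oxy}but-2-enoate | C/C=C(\OC(=O)c1c(C)cc(OC)c(C2OCCO2)c1OCOC)C(=O)OC
F5 | step 9 | 1-tert-butyl 5-methyl 2-acetyl-4-{[3-(1,3-dioxolan-2-yl)-4-methoxy-2-(methoxymethoxy)-6-methylbenzoyl]oxy}-3-methylpentanedioate (diastereomer mixture) | CC(=O)C(C(=O)OC(C)(C)C)C(C)C(OC(=O)c1c(C)cc(OC)c(C2OCCO2)c1OCOC)C(=O)OC
F6 | step 7 | 3-{[3-(1,3-dioxolan-2-yl)-4-methoxy-2-(methoxymethoxy)-6-methylbenzoyl]oxy}-4-oxopent-2-en-2-yl trifluoromethanesulfonate (either alkene geometry) | CC(OS(=O)(=O)C(F)(F)F)=C(OC(=O)c1c(C)cc(OC)c(C2OCCO2)c1OCOC)C(C)=O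
F7 | step 10 | tert-butyl 5-{[3-(1,3-dioxolan-2-yl)-4-methoxy-2-(methoxymethoxy)-6-methylbenzoyl]oxy}-6-methyl-2,4-dioxo-1-(phenylselanyl)cyclohexane-1-carboxylate (diastereomer mixture) | CC1C([Se]c2ccccc2)(C(=O)OC(C)(C)C)C(=O)CC(=O)C1OC(=O)c3c(C)cc(OC)c(C4OCCO4)c3OCOC
F8 | step 10 | tert-butyl 5-{[3-(1,3-dioxolan-2-yl)-4-methoxy-2-(methoxymethoxy)-6-methylbenzoyl]oxy}-6-methyl-2,4-dioxo-1-(phenylseleninyl)cyclohexane-1-carboxylate (diastereomer mixture) | CC1C([Se](=O)c2ccccc2)(C(=O)OC(C)(C)C)C(=O)CC(=O)C1OC(=O)c3c(C)cc(OC)c(C4OCCO4)c3OCOC
F9 | step 11 | 3-[(3-formyl-2-hydroxy-4-methoxy-6-methylbenzoyl)oxy]-4,6-dihydroxy-2-methylbenzoic acid | COc1cc(C)c(C(=O)Oc2c(C)c(C(=O)O)c(O)cc2O)c(O)c1C=O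
F10 | step 11 | 3-[chloro(methoxy)methyl]-5-[(3-formyl-2-hydroxy-4-methoxy-6-methylbenzoyl)oxy]-2,4-dihydroxy-6-methylbenzoic acid | COc1cc(C)c(C(=O)Oc2c(C)c(C(=O)O)c(O)c(C(Cl)OC)c2O)c(O)c1C=O
A1 | alternative 1 | 3-(benzyloxycarbonyl)-4,6-bis(benzyloxy)-2-methylphenyl 4-(benzyloxy)-6-methyl-2-oxo-2H-pyran-5-carboxylate | Cc1oc(=O)cc(OCc2ccccc2)c1C(=O)Oc1c(C)c(C(=O)OCc2ccccc2)c(OCc2ccccc2)cc1OCc1ccccc1
A2 | alternative 1 | 1,1-dimethoxyethene | C=C(OC)OC
A3 | alternative 1 | 3-(benzyloxycarbonyl)-4,6-bis(benzyloxy)-2-methylphenyl 2-(benzyloxy)-4-methoxy-6-methylbenzoate | COc1cc(C)c(C(=O)Oc2c(C)c(C(=O)OCc3ccccc3)c(OCc3ccccc3)cc2OCc2ccccc2)c(OCc2ccccc2)c1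
A4 | alternative 2 | 3-(tert-butoxycarbonyl)-4,6-bis(methoxymethoxy)-2-methylphenyl 3,5,7-trioxooctanoate | CC(=O)CC(=O)CC(=O)CC(=O)Oc1c(C)c(C(=O)OC(C)(C)C)c(OCOC)cc1OCOC
A5 | alternative 2 | 3-(tert-butoxycarbonyl)-4,6-bis(methoxymethoxy)-2-methylphenyl 2,4-dihydroxy-6-methylbenzoate | Cc1cc(O)cc(O)c1C(=O)Oc2c(C)c(C(=O)OC(C)(C)C)c(OCOC)cc2OCOC
A6 | alternative 3 | 4-methoxy-2,4-bis[(trimethylsilyl)oxy]buta-1,3-dien-1-yl 3-(1,3-dioxolan-2-yl)-4-methoxy-2-(methoxymethoxy)-6-methylbenzoate | COC(O[Si](C)(C)C)=CC(O[Si](C)(C)C)=COC(=O)c1c(C)cc(OC)c(C2OCCO2)c1OCOC
A7 | alternative 3 | tert-butyl but-2-ynoate | CC#CC(=O)OC(C)(C)C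
A8 | alternative 3 | tert-butyl 3-{[3-(1,3-dioxolan-2-yl)-4-methoxy-2-(methoxymethoxy)-6-methylbenzoyl]oxy}-4,6-dihydroxy-2-methylbenzoate (identical with 16) | COCOc1c(C3OCCO3)c(OC)cc(C)c1C(=O)Oc2c(C)c(C(=O)OC(C)(C)C)c(O)cc2O
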